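**Strategy.** Everything rests on cutting ring A out of the flavonol at C4a–C5 and C8–C8a. The four carbons released, C5(O)–C6(H)–C7(O)–C8(OMe), map onto methyl 4-methoxyacetoacetate. What stays behind, C4a=C8a, is the C5=C6 alkene of a 2-aryl-3-benzyloxy-4-pyranone. The bis(silyl) dienol ether of the ketoester is cycloadded to that alkene, which carries a p-tolylsulfinyl group as activator, regiochemical director and leaving group. One operation forms both bonds, closes ring A and aromatises it. It leaves 5-OH and 7-OH free beside 8-OMe, so ring A oxygens never need differentiation. The precursor pyranone is assembled convergently from three small pieces; hydrogenolysis ends the route.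

Key step: step 8

Assumption: all sulfoxides are racemic, and the alkene geometries drawn for the enaminone, the silyl enol ether and the diene are the expected major isomers. Neither point matters, because sulfur is expelled and every sp3 centre made in the cycloaddition is erased on aromatisation.

**Step 1**
Reactants: 1 3-hydroxy-4,5-dimethoxybenzoic acid
Product: 3 3-(benzyloxy)-4,5-dimethoxybenzoic acid, via benzyl ester 2 (not isolated)
Conditions: BnBr (2.3 equiv), K2CO3, DMF, 60 °C; then NaOH, H2O–MeOH, 60 °C; 1 M HCl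
Reagents that add atoms: benzyl bromide BrCc1ccccc1; sodium hydroxide [Na+].[OH-]
Why: Williamson alkylation of phenoxide and carboxylate, followed by saponification of the benzyl ester in the same flask, should leave only the aryl benzyl ether, which is inert to hydroxide.

**Step 2**
Reactants: 3 3-(benzyloxy)-4,5-dimethoxybenzoic acid
Product: 4 3-(benzyloxy)-4,5-dimethoxybenzoyl chloride
Conditions: (COCl)2, cat. DMF, CH2Cl2, 0 °C→rt; evaporated and used crude
Reagents that add atoms: oxalyl chloride O=C(Cl)C(=O)Cl
Why: DMF-catalysed (Vilsmeier-type) acid chloride formation is mild enough for aryl benzyl and aryl methyl ethers.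

**Step 3**
Reactants: 5 racemic methyl p-tolyl sulfoxide; 6 methyl benzyloxyacetate
Product: 7 racemic 1-(benzyloxy)-3-(p-tolylsulfinyl)propan-2-one
Conditions: 5 (2.1 equiv), LiN(i-Pr)2 (2.1 equiv), THF, −78 °C; then 6, −78→0 °C; 1 M HCl
Reagents that add atoms: none
Why: Claisen-type acylation of an α-sulfinyl carbanion by a simple ester is the standard entry to β-keto sulfoxides, the second equivalent of carbanion takes up the acidic proton of the product, and bringing sulfur in this early avoids having to attack an ester that already belongs to an enolisable 1,3-dicarbonyl.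

**Step 4**
Reactants: 7 racemic 1-(benzyloxy)-3-(p-tolylsulfinyl)propan-2-one
Product: 8 racemic (Z)-1-(benzyloxy)-4-(dimethylamino)-3-(p-tolylsulfinyl)but-3-en-2-one
Conditions: Me2NCH(OMe)2 (1.2 equiv), toluene, rt→50 °C
Reagents that add atoms: N,N-dimethylformamide dimethyl acetal COC(OC)N(C)C
Why: Aminomethylenation with an amide acetal should occur at the CH2 flanked by ketone and sulfoxide, far more acidic than the CH2OBn group, as in the preparation of 3-sulfinylchromones and of 2-aminomethylene 1,3-dicarbonyl compounds.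

**Step 5**
Reactants: 8 racemic (Z)-1-(benzyloxy)-4-(dimethylamino)-3-(p-tolylsulfinyl)but-3-en-2-one; 4 3-(benzyloxy)-4,5-dimethoxybenzoyl chloride
Product: 10 racemic 3-(benzyloxy)-2-[3-(benzyloxy)-4,5-dimethoxyphenyl]-5-(p-tolylsulfinyl)-4H-pyran-4-one, via acylated enaminone 9 (not isolated)
Conditions: 8 + 4 (1.1 equiv), THF, −78 °C, LiN(SiMe3)2 (2.3 equiv) added slowly; then 2 M HCl, THF, rt
Reagents that add atoms: none
Why: In-situ C-acylation of an enaminone anion by an acid chloride, followed by acid-induced addition–elimination of the aroyl enol oxygen at the aminomethylene carbon (6-endo, loss of Me2NH), is an established 4-pyranone synthesis from 2-aminomethylene β-dicarbonyl compounds, applied here with sulfinyl in place of the ester group.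

**Step 6**
Reactants: 11 methyl 4-methoxyacetoacetate
Product: 12 methyl (E)-4-methoxy-3-(trimethylsilyloxy)but-2-enoate
Conditions: Me3SiCl, Et3N, toluene, rt, 48 h; filtered, distilled
Reagents that add atoms: chlorotrimethylsilane C[Si](C)(C)Cl
Why: Amine-mediated O-silylation of the enolised β-ketoester should give the ester-conjugated silyl enol ether, the usual first stage of 1,3-bis(silyloxy)diene synthesis.

**Step 7**
Reactants: 12 methyl (E)-4-methoxy-3-(trimethylsilyloxy)but-2-enoate
Product: 13 (1Z,3Z)-1,4-dimethoxy-1,3-bis(trimethylsilyloxy)buta-1,3-diene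
Conditions: LiN(i-Pr)2 (1.3 equiv), THF, −78 °C; Me3SiCl, −78 °C→rt; hexane, filtered under Ar, used at once
Reagents that add atoms: chlorotrimethylsilane C[Si](C)(C)Cl
Why: γ-Deprotonation of the vinylogous ester at the CH2OMe group and O-silylation of the lithium dienolate is the standard second stage of 1,3-bis(silyloxy)diene synthesis and is tolerated by 4-alkoxy substituents.

**Step 8**
Reactants: 10 racemic 3-(benzyloxy)-2-[3-(benzyloxy)-4,5-dimethoxyphenyl]-5-(p-tolylsulfinyl)-4H-pyran-4-one; 13 (1Z,3Z)-1,4-dimethoxy-1,3-bis(trimethylsilyloxy)buta-1,3-diene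
Product: 16 3-(benzyloxy)-2-[3-(benzyloxy)-4,5-dimethoxyphenyl]-5,7-dihydroxy-8-methoxy-4H-chromen-4-one (3,3'-di-O-benzyl ether of the target), via cycloadduct 14 (not isolated), via dihydrochromenone 15 (not isolated)
Conditions: 13 (3 equiv), toluene (0.5 M), Ar, rt→80 °C; then 1 M HCl, THF, rt
Reagents that add atoms: none
Why: Proposed new method: the diene terminus with the largest HOMO coefficient, the OMe-bearing C4, should bond to pyranone C6 (β to the ketone, future C8a) and the ketene acetal carbon C1 to the sulfinyl-bearing C5 (future C4a, the same orientation in which such acetal carbons end up at the halogen-bearing carbon of haloquinones), either in a strongly asynchronous normal-electron-demand Diels–Alder reaction or, at the stepwise limit, by Mukaiyama–Michael addition and 6-exo-trig closure of the α-sulfinyl enolate onto the ester-level carbon, so that ring A is closed as a six-membered carbocycle by [4+2] annulation to give 14. Suprafacial addition places the sulfinyl group cis to C8a–H, the only β-hydrogen available, so warming should expel p-toluenesulfenic acid through a five-centre syn elimination to give 15, after which dilute acid collapses the mixed ketal at C5 with loss of methanol, removes C8–H by enolisation and cleaves the remaining silyl ether to deliver arene 16 with its chelated 5-OH. The nearest precedents in type are xanthone syntheses in which a chromone activated at C3 by sulfinyl or acyl takes up a silyloxydiene and then eliminates, and hydroxyanthraquinone syntheses from halogenated quinones and vinylketene acetals, whereas a monocyclic 4-pyranone has not yet served as the 2π partner. No stereocentre survives: the transient centres C4a, C5, C8 and C8a of 14 (cis fusion dictated by the ring alkene, the others uncontrolled) and the sulfur centre are all erased, so endo/exo and facial selectivity are irrelevant. The selectivities needed are orientation and choice of alkene: both acceptors on C5=C6, the C4 carbonyl and the sulfinyl group, make C6 the electrophilic end, whereas C2=C3 is fully substituted, conjugated to ring B and enriched by two oxygen donors. Lewis acids are left out to avoid silicon-induced Pummerer chemistry at sulfur, the silyl groups stay on until sulfur has left so that no C7 ketone can trigger retro-oxa-Michael opening of the pyranone ring, the surplus diene scavenges the sulfenic acid, and only mild acid is used so that no Wessely–Moser isomerisation to the 6-methoxy series can set in.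

**Step 9**
Reactants: 16 3-(benzyloxy)-2-[3-(benzyloxy)-4,5-dimethoxyphenyl]-5,7-dihydroxy-8-methoxy-4H-chromen-4-one
Product: 17 3,5,7-trihydroxy-2-(3-hydroxy-4,5-dimethoxyphenyl)-8-methoxy-4H-chromen-4-one (target)
Conditions: H2 (1 atm), Pd/C (10 wt% Pd), EtOAc–MeOH, rt, on chromatographed, sulfur-free 16
Reagents that add atoms: none
Why: Catalytic hydrogenolysis should cleave both benzylic C–O bonds while the methyl ethers and the fully conjugated chromenone, including C2=C3, remain untouched, as is routine for benzylated flavonols.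

**Compound list**
1 | 3-hydroxy-4,5-dimethoxybenzoic acid | COc1cc(C(=O)O)cc(O)c1OC | starting material
2 | benzyl 3-(benzyloxy)-4,5-dimethoxybenzoate | COc1cc(C(=O)OCc2ccccc2)cc(OCc2ccccc2)c1OC | intermediate
3 | 3-(benzyloxy)-4,5-dimethoxybenzoic acid | COc1cc(C(=O)O)cc(OCc2ccccc2)c1OC | intermediate
4 | 3-(benzyloxy)-4,5-dimethoxybenzoyl chloride | COc1cc(C(=O)Cl)cc(OCc2ccccc2)c1OC | intermediate
5 | methyl p-tolyl sulfoxide (racemic) | Cc1ccc(S(C)=O)cc1 | starting material
6 | methyl benzyloxyacetate | COC(=O)COCc1ccccc1 | starting material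
7 | 1-(benzyloxy)-3-(p-tolylsulfinyl)propan-2-one (racemic) | Cc1ccc(S(=O)CC(=O)COCc2ccccc2)cc1 | intermediate
8 | (Z)-1-(benzyloxy)-4-(dimethylamino)-3-(p-tolylsulfinyl)but-3-en-2-one (racemic; push–pull alkene, configurationally labile) | CN(C)/C=C(/C(=O)COCc1ccccc1)S(=O)c1ccc(C)cc1 | intermediate
9 | 2-(benzyloxy)-1-[3-(benzyloxy)-4,5-dimethoxyphenyl]-5-(dimethylamino)-4-(p-tolylsulfinyl)pent-4-ene-1,3-dione (diastereomer and enol mixture at C2) | CN(C)/C=C(/C(=O)C(OCc1ccccc1)C(=O)c1cc(OCc2ccccc2)c(OC)c(OC)c1)S(=O)c1ccc(C)cc1 | intermediate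
10 | 3-(benzyloxy)-2-[3-(benzyloxy)-4,5-dimethoxyphenyl]-5-(p-tolylsulfinyl)-4H-pyran-4-one (racemic) | Cc1ccc(S(=O)c2coc(-c3cc(OCc4ccccc4)c(OC)c(OC)c3)c(OCc3ccccc3)c2=O)cc1 | intermediate
11 | methyl 4-methoxyacetoacetate | COCC(=O)CC(=O)OC | starting material
12 | methyl (E)-4-methoxy-3-(trimethylsilyloxy)but-2-enoate | COC/C(O[Si](C)(C)C)=C\C(=O)OC | intermediate
13 | (1Z,3Z)-1,4-dimethoxy-1,3-bis(trimethylsilyloxy)buta-1,3-diene | CO/C=C(O[Si](C)(C)C)/C=C(/OC)O[Si](C)(C)C | intermediate
14 | 3-(benzyloxy)-2-[3-(benzyloxy)-4,5-dimethoxyphenyl]-5,8-dimethoxy-4a-(p-tolylsulfinyl)-5,7-bis(trimethylsilyloxy)-4a,5,8,8a-tetrahydro-4H-chromen-4-one (racemic, cis-fused, sulfinyl and C8a–H on the same face; mixture at C5, C8 and S) | COC1C(O[Si](C)(C)C)=CC(OC)(O[Si](C)(C)C)[C@@]2(S(=O)c3ccc(C)cc3)C(=O)C(OCc3ccccc3)=C(c3cc(OCc4ccccc4)c(OC)c(OC)c3)O[C@@H]12 | intermediate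
15 | 3-(benzyloxy)-2-[3-(benzyloxy)-4,5-dimethoxyphenyl]-5,8-dimethoxy-5,7-bis(trimethylsilyloxy)-5,8-dihydro-4H-chromen-4-one (mixture at C5 and C8) | COC1C(O[Si](C)(C)C)=CC(OC)(O[Si](C)(C)C)C2=C1OC(c1cc(OCc3ccccc3)c(OC)c(OC)c1)=C(OCc1ccccc1)C2=O | intermediate
16 | 3-(benzyloxy)-2-[3-(benzyloxy)-4,5-dimethoxyphenyl]-5,7-dihydroxy-8-methoxy-4H-chromen-4-one | COc1c(O)cc(O)c2c(=O)c(OCc3ccccc3)c(-c3cc(OCc4ccccc4)c(OC)c(OC)c3)oc12 | intermediate
17 | 3,5,7-trihydroxy-2-(3-hydroxy-4,5-dimethoxyphenyl)-8-methoxy-4H-chromen-4-one | COc1cc(-c2oc3c(OC)c(O)cc(O)c3c(=O)c2O)cc(O)c1OC | target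

**Total steps:** 9. **Longest linear sequence:** 5 steps (3, 4, 5, 8, 9; equally 1, 2, 5, 8, 9).

**Steps most likely to fail**

**Risk 1, step 8.**
- What may go wrong:
  - The pyranone alkene may be too weak a dienophile.
  - The diene may degrade by silyl migration or hydrolysis before it adds.
  - Conjugate addition may stop without ring closure and open the pyranone.
  - The liberated sulfenic acid may sulfenylate the electron-rich ring A.
- The fallback uses only known chemistry. It sets out from acid chloride 4 and returns at target 17.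
- Hoesch acylation of phloroglucinol with benzyloxyacetonitrile (HCl, ZnCl2, Et2O, 0 °C; then hot water) should give 2-(benzyloxy)-1-(2,4,6-trihydroxyphenyl)ethan-1-one F1.
- Its polyanion (LiN(SiMe3)2, 5 equiv, THF, −78 °C) is C-aroylated by 4 to 2-(benzyloxy)-1-[3-(benzyloxy)-4,5-dimethoxyphenyl]-3-(2,4,6-trihydroxyphenyl)propane-1,3-dione F2.
- F2 cyclodehydrates (cat. TsOH, toluene, 80 °C) to 3-(benzyloxy)-2-[3-(benzyloxy)-4,5-dimethoxyphenyl]-5,7-dihydroxy-4H-chromen-4-one F3.
- Benzylation of the unchelated 7-OH (BnBr, 1 equiv, K2CO3, acetone) gives the 3,7,3'-tri-O-benzyl-5-hydroxyflavone F4.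
- Elbs persulfate oxidation (K2S2O8, KOH, aqueous pyridine) attacks C8, the position para to the free 5-OH, and gives the potassium 8-sulfate F5.
- F5 is hydrolysed (aqueous HCl, Na2SO3) to the 5,8-dihydroxyflavone F6.
- The unchelated 8-OH is methylated (Me2SO4, 1 equiv, K2CO3, acetone) to the 3,7,3'-tri-O-benzyl ether of the target F7.
- Hydrogenolysis of F7 under the conditions of step 9 gives 17.

**Risk 2, step 5.**
- What may go wrong:
  - The enolate may be O-acylated instead of C-acylated.
  - The amide base may consume the acid chloride.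
  - The sulfoxide oxygen may be acylated.
- The fallback reverses the order of events. It sets out from 7 and 4 and returns at 10.
- Acid chloride 4 is converted (MeNHOMe·HCl, Et3N, CH2Cl2) into 3-(benzyloxy)-N,4,5-trimethoxy-N-methylbenzamide F8.
- The dianion of 7 (LiN(i-Pr)2, 2.5 equiv, THF, −78→−20 °C) is acylated at its more reactive γ-carbon, the CH2OBn carbon. This gives 2-(benzyloxy)-1-[3-(benzyloxy)-4,5-dimethoxyphenyl]-4-(p-tolylsulfinyl)butane-1,3-dione F9.
- Me2NCH(OMe)2 then condenses at the only remaining CH2, and mild acid closes the ring through 9 to 10.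

**Risk 3, step 9.**
- What may go wrong:
  - Sulfur residues carried over from step 8 may poison the palladium surface.
  - The hindered 3-O-benzyl ether may cleave so slowly that reduction of the pyranone ring begins.
- The fallback sets out from 16 and returns at 17.
- It replaces hydrogenolysis by Lewis-acid debenzylation with a cation scavenger (BCl3, pentamethylbenzene, CH2Cl2, −78 °C; then MeOH). At this temperature aryl methyl ethers are spared.
- This fallback makes no new compound (F0).

**Further compounds**
F1 | step 8 | 2-(benzyloxy)-1-(2,4,6-trihydroxyphenyl)ethan-1-one | O=C(COCc1ccccc1)c1c(O)cc(O)cc1O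
F2 | step 8 | 2-(benzyloxy)-1-[3-(benzyloxy)-4,5-dimethoxyphenyl]-3-(2,4,6-trihydroxyphenyl)propane-1,3-dione | COc1cc(C(=O)C(OCc2ccccc2)C(=O)c2c(O)cc(O)cc2O)cc(OCc2ccccc2)c1OC
F3 | step 8 | 3-(benzyloxy)-2-[3-(benzyloxy)-4,5-dimethoxyphenyl]-5,7-dihydroxy-4H-chromen-4-one | COc1cc(-c2oc3cc(O)cc(O)c3c(=O)c2OCc2ccccc2)cc(OCc2ccccc2)c1OC
F4 | step 8 | 3,7-bis(benzyloxy)-2-[3-(benzyloxy)-4,5-dimethoxyphenyl]-5-hydroxy-4H-chromen-4-one | COc1cc(-c2oc3cc(OCc4ccccc4)cc(O)c3c(=O)c2OCc2ccccc2)cc(OCc2ccccc2)c1OC
F5 | step 8 | potassium 3,7-bis(benzyloxy)-2-[3-(benzyloxy)-4,5-dimethoxyphenyl]-5-hydroxy-4-oxo-4H-chromen-8-yl sulfate | COc1cc(-c2oc3c(OS(=O)(=O)[O-])c(OCc4ccccc4)cc(O)c3c(=O)c2OCc2ccccc2)cc(OCc2ccccc2)c1OC.[K+]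
F6 | step 8 | 3,7-bis(benzyloxy)-2-[3-(benzyloxy)-4,5-dimethoxyphenyl]-5,8-dihydroxy-4H-chromen-4-one | COc1cc(-c2oc3c(O)c(OCc4ccccc4)cc(O)c3c(=O)c2OCc2ccccc2)cc(OCc2ccccc2)c1OC
F7 | step 8 | 3,7-bis(benzyloxy)-2-[3-(benzyloxy)-4,5-dimethoxyphenyl]-5-hydroxy-8-methoxy-4H-chromen-4-one | COc1cc(-c2oc3c(OC)c(OCc4ccccc4)cc(O)c3c(=O)c2OCc2ccccc2)cc(OCc2ccccc2)c1OC
F8 | step 5 | 3-(benzyloxy)-N,4,5-trimethoxy-N-methylbenzamide | CON(C)C(=O)c1cc(OCc2ccccc2)c(OC)c(OC)c1
F9 | step 5 | 2-(benzyloxy)-1-[3-(benzyloxy)-4,5-dimethoxyphenyl]-4-(p-tolylsulfinyl)butane-1,3-dione (racemic, diastereomer and enol mixture) | Cc1ccc(S(=O)CC(=O)C(OCc2ccccc2)C(=O)c2cc(OCc3ccccc3)c(OC)c(OC)c2)cc1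
F0 | step 9 | none | none
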